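In 3,7-dioxabicyclo[3.3.0]octane numbering (C1 carries OH, C2 and C6 the aryl groups), the oxolane ring C6–O7–C8–C1–C5 is disconnected at O7–C6 and traced back to a cyclopropane C1–C5–C6. The key step exploits the 1,3-relationship between the benzylic carbon C6 and C1, which carries the C2 lactone carbonyl and the C8 hydroxymethyl group: acid opens this donor–acceptor bond and the CH2OH oxygen closes on C6, a two-atom ring expansion that gives the cis-fused dioxabicyclooctanone with exo aryl in one operation. The precursor is a cyclopropane-fused butyrolactone from an enantioselective organocatalytic cyclopropanation. Bridgehead hydroxylation, aryllithium addition and convex-face hydride reduction (endo aryl at C2) complete the target.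

Key step: step 4

Remark on numbering: the atoms C1, C2, O3, C4, C5 and C6 keep these numbers in the 3-oxabicyclo[3.1.0]hexane intermediates and in the 3,7-dioxabicyclo[3.3.0]octane products.

Assumption: the (S)-diphenylprolinol silyl ether directs the malonate to the face of the E-iminium ion opposite its diphenyl(silyloxy)methyl group, which gives the (2S,3R)-cyclopropane 3; if the sense were opposite, the (R)-catalyst would be used.

Step 1
Reactants: 1 (E)-3,4-dimethoxycinnamaldehyde; 2 diethyl bromomalonate
Product: 3 diethyl (2S,3R)-2-(3,4-dimethoxyphenyl)-3-formylcyclopropane-1,1-dicarboxylate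
Conditions: (S)-α,α-diphenylprolinol trimethylsilyl ether (20 mol %), 2,6-lutidine (1.1 equiv), CH2Cl2, 0 °C
Reagents that add atoms: none
Why: Iminium–enamine organocascade (Michael-initiated ring closure) in which the bromomalonate adds to the β-carbon anti to the diphenyl(silyloxy)methyl group and the enamine then displaces bromide (3-exo-tet) to the trans-cyclopropane, which fixes the later C5 of the target.

Step 2
Reactants: 3 diethyl (2S,3R)-2-(3,4-dimethoxyphenyl)-3-formylcyclopropane-1,1-dicarboxylate
Product: 7 (1S,5R,6S)-6-(3,4-dimethoxyphenyl)-2-oxo-3-oxabicyclo[3.1.0]hexane-1-carboxylic acid, via hydroxy diester 4 (not isolated), via lactone ester 5 (not isolated), via dilithium hydroxy dicarboxylate 6 (not isolated)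
Conditions: NaBH4, EtOH, 0 °C; acetone; then LiOH, H2O, 50 °C; then 1 M HCl, 0 °C, pH 2
Reagents that add atoms: lithium hydroxide, [Li+].[OH-]
Why: Chemoselective borohydride reduction of the aldehyde, lactonisation of the new alcohol onto the cis ester, saponification of the remaining ester and re-lactonisation on acidification should give the lactone acid without touching a stereocentre.

Step 3
Reactants: 7 (1S,5R,6S)-6-(3,4-dimethoxyphenyl)-2-oxo-3-oxabicyclo[3.1.0]hexane-1-carboxylic acid
Product: 8 (1S,5R,6S)-6-(3,4-dimethoxyphenyl)-1-(hydroxymethyl)-3-oxabicyclo[3.1.0]hexan-2-one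
Conditions: BH3·SMe2, THF, 0 to 23 °C; then MeOH
Reagents that add atoms: none
Why: Borane reduces a free carboxylic acid through its acyloxyborane much faster than a lactone (chemoselective carboxylic acid reduction), so the hydroxymethyl group should form on C1 with all stereocentres untouched.

Step 4
Reactants: 8 (1S,5R,6S)-6-(3,4-dimethoxyphenyl)-1-(hydroxymethyl)-3-oxabicyclo[3.1.0]hexan-2-one
Product: 10 (1R,5R,6S)-6-(3,4-dimethoxyphenyl)-3,7-dioxabicyclo[3.3.0]octan-2-one, via ring-opened zwitterion 9 (not isolated)
Conditions: Sc(OTf)3 (10 mol %), CH2Cl2 (0.01 M), 4 Å molecular sieves, 0 to 23 °C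
Reagents that add atoms: none
Why: Proposed new method: Sc(OTf)3 on the lactone carbonyl ionises the push–pull C1–C6 bond (aryl donor on C6, acceptor on C1) to a metal enolate and a benzylic cation stabilised as a para-quinone-methide oxocarbenium ion, the geminal CH2OH oxygen captures the cation and the enol is protonated, so that the carbocycle C1–C5–C6 grows by the CH2–O unit into the oxolane C6–O7–C8–C1–C5. The closest known reaction types are the Cloke–Wilson rearrangement of acylcyclopropanes, the acid-mediated isomerisation of 2-arylcyclopropane-1,1-dicarboxylates to butyrolactones and the Lewis-acid alcoholysis of aryl donor–acceptor cyclopropanes; what is new is an alcohol oxygen on the acceptor carbon in the role of the carbonyl oxygen. The oxolane closes in the 5-exo-trig mode, the oxygen attacking the cationic carbon whose π bond to the arene lies outside the new ring. C6 is controlled by the untouched C5 stereocentre, because closure through the rotamer with the aryl group anti to C4 gives the exo (2,3-trans) aryl group and reversible ionisation of the electron-rich benzylic ether should let any endo isomer converge on it; C1 is controlled by the ring fusion, since the enol can only be protonated to the cis-fused bicycle. The step needs cleavage of C1–C6 and not of C1–C5, capture by the internal hydroxyl and not by a second molecule, and exo selectivity; the donor and acceptor flank only the C1–C6 bond, the nucleophile sits on the acceptor carbon, and high dilution disfavours intermolecular capture.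

Step 5
Reactants: 10 (1R,5R,6S)-6-(3,4-dimethoxyphenyl)-3,7-dioxabicyclo[3.3.0]octan-2-one
Product: 12 (1S,5R,6S)-6-(3,4-dimethoxyphenyl)-1-hydroxy-3,7-dioxabicyclo[3.3.0]octan-2-one, via potassium enolate 11 (not isolated)
Conditions: KN(SiMe3)2, THF, −78 °C; then 2-(phenylsulfonyl)-3-phenyloxaziridine, −78 °C; NH4Cl aq.
Reagents that add atoms: 2-(phenylsulfonyl)-3-phenyloxaziridine, O=S(=O)(N1OC1c1ccccc1)c1ccccc1
Why: Enolate hydroxylation with an N-sulfonyloxaziridine, in which the C1 enolate can only accept oxygen on the convex face (hydroxyl cis to H-5, 1S) and loss of the ring oxygen by β-elimination is disfavoured as a retro-5-endo-trig opening.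

Step 6
Reactants: 12 (1S,5R,6S)-6-(3,4-dimethoxyphenyl)-1-hydroxy-3,7-dioxabicyclo[3.3.0]octan-2-one; 13 4-bromo-1,2-dimethoxybenzene
Product: 15 (1S,5R,6S)-2,6-bis(3,4-dimethoxyphenyl)-3,7-dioxabicyclo[3.3.0]octane-1,2-diol (lactol, either configuration at C2, in equilibrium with its open hydroxy ketone), via 3,4-dimethoxyphenyllithium 14 (not isolated)
Conditions: 13 (3.3 equiv), n-BuLi (3.2 equiv), THF, −78 °C; then 12, −78 °C; NH4Cl aq.
Reagents that add atoms: none
Why: Bromine–lithium exchange gives the aryllithium, whose first equivalent deprotonates the tertiary alcohol and whose second adds to the lactone carbonyl (1,2-addition of an organolithium to a lactone) to a chelated tetrahedral dilithium salt that should persist at low temperature; C2 is not yet a lasting stereocentre.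

Step 7
Reactants: 15 (1S,5R,6S)-2,6-bis(3,4-dimethoxyphenyl)-3,7-dioxabicyclo[3.3.0]octane-1,2-diol
Product: 17 (1S,2S,5R,6S)-2,6-bis(3,4-dimethoxyphenyl)-3,7-dioxabicyclo[3.3.0]octan-1-ol, via oxocarbenium ion 16 (not isolated)
Conditions: Et3SiH (5 equiv), BF3·OEt2 (3 equiv), CH2Cl2, −78 to −40 °C; NaHCO3 aq.
Reagents that add atoms: none
Why: Ionic hydrogenation of the lactol (BF3-promoted ionisation to the cyclic aryl oxocarbenium ion, then hydride transfer from the silane) should deliver hydride on the convex face syn to the C1 hydroxyl, so that H-2 is cis to the hydroxyl and the aryl group takes the endo position (2S).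

Compound list
1 | (E)-3,4-dimethoxycinnamaldehyde | COc1ccc(/C=C/C=O)cc1OC | starting material
2 | diethyl bromomalonate | CCOC(=O)C(Br)C(=O)OCC | starting material
3 | diethyl (2S,3R)-2-(3,4-dimethoxyphenyl)-3-formylcyclopropane-1,1-dicarboxylate | CCOC(=O)C1(C(=O)OCC)[C@H](C=O)[C@H]1c1ccc(OC)c(OC)c1 | intermediate
4 | diethyl (2S,3R)-2-(3,4-dimethoxyphenyl)-3-(hydroxymethyl)cyclopropane-1,1-dicarboxylate (not isolated) | CCOC(=O)C1(C(=O)OCC)[C@H](CO)[C@H]1c1ccc(OC)c(OC)c1 | intermediate
5 | ethyl (1S,5R,6S)-6-(3,4-dimethoxyphenyl)-2-oxo-3-oxabicyclo[3.1.0]hexane-1-carboxylate (not isolated) | CCOC(=O)[C@@]12C(=O)OC[C@@H]1[C@H]2c1ccc(OC)c(OC)c1 | intermediate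
6 | dilithium (2S,3R)-2-(3,4-dimethoxyphenyl)-3-(hydroxymethyl)cyclopropane-1,1-dicarboxylate (not isolated) | [Li+].[Li+].[O-]C(=O)C1(C([O-])=O)[C@H](CO)[C@H]1c1ccc(OC)c(OC)c1 | intermediate
7 | (1S,5R,6S)-6-(3,4-dimethoxyphenyl)-2-oxo-3-oxabicyclo[3.1.0]hexane-1-carboxylic acid | OC(=O)[C@@]12C(=O)OC[C@@H]1[C@H]2c1ccc(OC)c(OC)c1 | intermediate
8 | (1S,5R,6S)-6-(3,4-dimethoxyphenyl)-1-(hydroxymethyl)-3-oxabicyclo[3.1.0]hexan-2-one | OC[C@@]12C(=O)OC[C@@H]1[C@H]2c1ccc(OC)c(OC)c1 | intermediate
9 | ring-opened zwitterion: lactone enolate bearing the CH2OH group on C1 and a 3,4-dimethoxybenzyl cation on C5, drawn without the metal (not isolated) | OCC1=C([O-])OC[C@@H]1[CH+]c1ccc(OC)c(OC)c1 | intermediate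
10 | (1R,5R,6S)-6-(3,4-dimethoxyphenyl)-3,7-dioxabicyclo[3.3.0]octan-2-one (aryl exo, cis-fused) | COc1ccc([C@H]2OC[C@H]3[C@@H]2COC3=O)cc1OC | intermediate
11 | potassium enolate of 10 at C1–C2 (not isolated) | COc1ccc([C@H]2OCC3=C([O-])OC[C@H]23)cc1OC.[K+] | intermediate
12 | (1S,5R,6S)-6-(3,4-dimethoxyphenyl)-1-hydroxy-3,7-dioxabicyclo[3.3.0]octan-2-one | COc1ccc([C@H]2OC[C@@]3(O)[C@@H]2COC3=O)cc1OC | intermediate
13 | 4-bromo-1,2-dimethoxybenzene | COc1ccc(Br)cc1OC | starting material
14 | 3,4-dimethoxyphenyllithium (not isolated) | [Li]c1ccc(OC)c(OC)c1 | intermediate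
15 | (1S,5R,6S)-2,6-bis(3,4-dimethoxyphenyl)-3,7-dioxabicyclo[3.3.0]octane-1,2-diol (lactol, C2 unassigned) | COc1ccc([C@H]2OC[C@@]3(O)[C@@H]2COC3(O)c2ccc(OC)c(OC)c2)cc1OC | intermediate
16 | cyclic 2-aryl oxocarbenium ion derived from 15 (not isolated) | COc1ccc([C@H]2OC[C@@]3(O)[C@@H]2C[O+]=C3c2ccc(OC)c(OC)c2)cc1OC | intermediate
17 | (1S,2S,5R,6S)-2,6-bis(3,4-dimethoxyphenyl)-3,7-dioxabicyclo[3.3.0]octan-1-ol (C6 aryl exo, C2 aryl endo and trans to the hydroxyl) | COc1ccc([C@H]2OC[C@@]3(O)[C@@H]2CO[C@H]3c2ccc(OC)c(OC)c2)cc1OC | target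

Total step count: 7. Longest linear sequence: 7 steps (1 to 17).

Steps most likely to fail

Step 4 (Proposed new method). The singly activated cyclopropane may fail to ionise, or the benzylic cation may be lost to elimination or to capture by a second molecule before the geminal hydroxymethyl oxygen reaches it. The fallback uses known chemistry and sets out from 8. Dess–Martin oxidation should give the aldehyde (1S,5R,6S)-6-(3,4-dimethoxyphenyl)-2-oxo-3-oxabicyclo[3.1.0]hexane-1-carbaldehyde F1, a doubly activated formylcyclopropane. A Cloke–Wilson rearrangement (Yb(OTf)3, CH2Cl2, 23 °C, or gentle heating) should then expand it through the aldehyde oxygen to the fused 2,3-dihydrofuran (5R,6S)-6-(3,4-dimethoxyphenyl)-3,7-dioxabicyclo[3.3.0]oct-1(8)-en-2-one F2. Hydrogenation of the enol ether double bond from the convex face (H2, Rh/Al2O3, ethyl acetate) comes back to the route at 10.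

Step 7. Hydride may be delivered to the concave face, or the Lewis acid may re-ionise the new benzylic ether and epimerise C2, either of which erodes the endo configuration. The fallback sets out from 15 and fixes C2 before ring closure. Chelation-controlled reduction of the open hydroxy ketone tautomer (Zn(BH4)2, Et2O, −20 °C, hydride from the C8 side of the zinc chelate) should give the triol (3S,4R,5S)-5-(3,4-dimethoxyphenyl)-3-[(S)-(3,4-dimethoxyphenyl)(hydroxy)methyl]-4-(hydroxymethyl)oxolan-3-ol F3. Selective sulfonylation of the primary hydroxyl (TsCl, pyridine, 0 °C) gives the primary 4-toluenesulfonate of this triol F4. Williamson closure (NaH, THF, 5-exo-tet by the benzylic alkoxide, retention at the carbinol carbon) comes back to the route at 17.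

Step 6. The tetrahedral intermediate may collapse and take up a second aryl group, or the lactone, deactivated by the neighbouring lithium alkoxide, may react incompletely. The fallback sets out from 12. Aminolysis of the lactone (N,O-dimethylhydroxylamine hydrochloride, i-PrMgCl, THF, −20 °C) should give (3S,4R,5S)-5-(3,4-dimethoxyphenyl)-3-hydroxy-4-(hydroxymethyl)-N-methoxy-N-methyloxolane-3-carboxamide F5. Its magnesium alkoxides are treated directly with an excess of aryllithium 14; the chelated adduct of the N-methoxy-N-methylamide cannot add a second aryl group. Aqueous work-up releases the hydroxy ketone, which closes to the lactol and comes back to the route at 15.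

Further compounds
F1 | step 4 | (1S,5R,6S)-6-(3,4-dimethoxyphenyl)-2-oxo-3-oxabicyclo[3.1.0]hexane-1-carbaldehyde | O=C[C@@]12C(=O)OC[C@@H]1[C@H]2c1ccc(OC)c(OC)c1
F2 | step 4 | (5R,6S)-6-(3,4-dimethoxyphenyl)-3,7-dioxabicyclo[3.3.0]oct-1(8)-en-2-one | COc1ccc([C@H]2OC=C3[C@@H]2COC3=O)cc1OC
F3 | step 7 | (3S,4R,5S)-5-(3,4-dimethoxyphenyl)-3-[(S)-(3,4-dimethoxyphenyl)(hydroxy)methyl]-4-(hydroxymethyl)oxolan-3-ol | COc1ccc([C@H]2OC[C@](O)([C@@H](O)c3ccc(OC)c(OC)c3)[C@@H]2CO)cc1OC
F4 | step 7 | primary 4-toluenesulfonate of F3 | COc1ccc([C@H]2OC[C@](O)([C@@H](O)c3ccc(OC)c(OC)c3)[C@@H]2COS(=O)(=O)c2ccc(C)cc2)cc1OC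
F5 | step 6 | (3S,4R,5S)-5-(3,4-dimethoxyphenyl)-3-hydroxy-4-(hydroxymethyl)-N-methoxy-N-methyloxolane-3-carboxamide | CON(C)C(=O)[C@@]1(O)CO[C@H](c2ccc(OC)c(OC)c2)[C@H]1CO
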